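## Retrosynthetic overview

1. Last operations: global desilylation; each CH2OH on C8 comes from a vinyl group (oxidative cleavage, reduction); each ArCH2 group on C8′ comes from copper-catalysed aryl-Grignard opening of a spiro-epoxide.
2. Key disconnection: the C7–C8 bond of the tetrahydrofuran (ring O–C7–C8–C8′–C9′). C7, the O,aryl-substituted carbon, becomes an oxocarbenium ion (biaryl aldehyde plus the C9′ oxygen); C8 is the γ-carbon of an allylsilane whose silicon is held by the second CH2O arm of C8′ in a seven-membered 1,2-oxasilepine. The enabling feature is that C8′ carries an oxygen and two CH2 arms (ring C9′H2–O, and C7′H2, kept as CH2O until the aryl is attached) next to C8 with its one-carbon branch (vinyl = masked CH2OH).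
3. Both halves use one chiral siloxane 14 (2-vinylglycerol, desymmetrised, oxasilepine by RCM). The first tetrahydrofuran, built on 5-bromovanillin, is rearranged by ring-opening Friedel–Crafts closure to the aryltetralin; Suzuki coupling then gives biaryl aldehyde 36.
4. Order of rings: oxasilepine (temporary) → first tetrahydrofuran (temporary) → tetralin → biaryl bond → dioxolane and oxasilepine (temporary) → tetrahydrofuran of the target (key step).

Key step: step 19

Assumption: in step 3 the (R,R)-ligand is taken to acylate the arm that gives (R)-6; if the sense of induction is the opposite, the (S,S)-ligand is used and nothing else changes.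

Remark: lignan locants used below: C7 = ArCH–O, C8 = ring CH with the one-carbon branch, C8′ = ring C–OH, C9′ = ring OCH2, C7′ = benzylic CH2. TIPS = tri(propan-2-yl)silyl, TBDPS = tert-butyldiphenylsilyl, TMS = trimethylsilyl.

## Route

Step 1
Reactants: 1 2,2-dimethyl-1,3-dioxan-5-one; 2 vinylmagnesium bromide
Product: 3 5-ethenyl-2,2-dimethyl-1,3-dioxan-5-ol
Conditions: THF, −78 → 0 °C; aq. NH4Cl
Reagents that add atoms: vinylmagnesium bromide, C=C[Mg]Br
Why: Grignard 1,2-addition to an unhindered ketone; the product is achiral because the new carbinol carbon lies on the mirror plane of the dioxane.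

Step 2
Reactants: 3 5-ethenyl-2,2-dimethyl-1,3-dioxan-5-ol
Product: 4 2-(hydroxymethyl)but-3-ene-1,2-diol (2-vinylglycerol)
Conditions: Dowex 50WX8 (H+ form), MeOH/H2O 9:1, rt
Reagents that add atoms: none
Why: Acid-catalysed hydrolysis of the isopropylidene acetal should give the prochiral triol without touching the tertiary allylic alcohol.

Step 3
Reactants: 4 2-vinylglycerol; 5 benzoyl chloride
Product: 6 (2R)-2-hydroxy-2-(hydroxymethyl)but-3-en-1-yl benzoate
Conditions: CuCl2 (5 mol%), (R,R)-2,2′-(propane-2,2-diyl)bis(4-phenyl-4,5-dihydro-1,3-oxazole) (5 mol%), Et3N (1.0 equiv), THF, 0 °C → rt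
Reagents that add atoms: benzoyl chloride, O=C(Cl)c1ccccc1
Why: Copper–bis(oxazoline)-catalysed monobenzoylation of a diol, used as a desymmetrisation of a 2-substituted glycerol: the tertiary OH and one enantiotopic CH2OH chelate the chiral copper centre and only that bound primary OH is acylated, which sets the quaternary stereocentre (R).

Step 4
Reactants: 7 dichlorodi(propan-2-yl)silane; 8 allylmagnesium bromide
Product: 9 chloro(prop-2-en-1-yl)di(propan-2-yl)silane
Conditions: Et2O, −20 °C → rt, 1.0 equiv of 8; filtration, distillation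
Reagents that add atoms: allylmagnesium bromide, C=CC[Mg]Br
Why: Nucleophilic substitution at silicon; the two isopropyl groups slow the second substitution, so the monochloride should be obtained.

Step 5
Reactants: 6 monobenzoate; 9 chloro(allyl)diisopropylsilane
Product: 10 (2S)-2-hydroxy-2-({[di(propan-2-yl)(prop-2-en-1-yl)silyl]oxy}methyl)but-3-en-1-yl benzoate
Conditions: imidazole (2.2 equiv), CH2Cl2, 0 °C → rt
Reagents that add atoms: chloro(prop-2-en-1-yl)di(propan-2-yl)silane, C=CC[Si](Cl)(C(C)C)C(C)C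
Why: Chemoselective O-silylation of the primary hydroxyl (the tertiary one is too hindered for this chlorosilane); the stereocentre is untouched and the bulky silyl group should not migrate.

Step 6
Reactants: 10 silyl ether
Product: 11 [(6S)-6-hydroxy-2,2-di(propan-2-yl)-2,3,6,7-tetrahydro-1,2-oxasilepin-6-yl]methyl benzoate
Conditions: second-generation Grubbs catalyst RuCl2(=CHPh)(PCy3)(H2IMes) (3 mol%), CH2Cl2 (0.005 M), 40 °C
Reagents that add atoms: none
Why: Ring-closing metathesis of the allylsilane with the vinyl group should close the seven-membered cyclic allylsiloxane, whose ring size enforces the Z alkene.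

Step 7
Reactants: 11 oxasilepine benzoate; 12 1-(trimethylsilyl)imidazole
Product: 14 (6S)-2,2-di(propan-2-yl)-6-(trimethylsilyloxy)-6-[(trimethylsilyloxy)methyl]-2,3,6,7-tetrahydro-1,2-oxasilepine, via diol 13 (not isolated)
Conditions: DIBAL-H (iBu2AlH, 2.5 equiv), CH2Cl2, −78 °C; Rochelle salt; crude diol, then 12 (3 equiv), CH2Cl2, 0 °C → rt
Reagents that add atoms: 1-(trimethylsilyl)imidazole, C[Si](C)(C)n1ccnc1
Why: Reductive cleavage of the benzoate (chosen over basic methanolysis so that no free alkoxide can move silicon between the two CH2O arms), then silylation of both hydroxyls by a strong silyl donor; no bond to the stereocentre is broken.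

Step 8
Reactants: 15 5-bromovanillin; 16 chlorotri(propan-2-yl)silane
Product: 17 3-bromo-5-methoxy-4-(triisopropylsilyloxy)benzaldehyde
Conditions: imidazole, DMF, rt → 40 °C
Reagents that add atoms: chlorotri(propan-2-yl)silane, CC(C)[Si](Cl)(C(C)C)C(C)C
Why: Imidazole-assisted O-silylation of the phenol; the TIPS ether is chosen because it should survive Grignard, Suzuki and Lewis-acid steps and leave at the end with fluoride.

Step 9
Reactants: 18 4-bromo-2-methoxyphenol; 16 chlorotri(propan-2-yl)silane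
Product: 19 (4-bromo-2-methoxyphenoxy)tri(propan-2-yl)silane
Conditions: imidazole, DMF, rt
Reagents that add atoms: chlorotri(propan-2-yl)silane, CC(C)[Si](Cl)(C(C)C)C(C)C
Why: Standard phenol silylation giving the precursor of the 4-oxy-3-methoxyphenyl Grignard reagent.

Step 10
Reactants: 20 5-bromo-2-methoxyphenol; 16 chlorotri(propan-2-yl)silane
Product: 21 (5-bromo-2-methoxyphenoxy)tri(propan-2-yl)silane
Conditions: imidazole, DMF, rt
Reagents that add atoms: chlorotri(propan-2-yl)silane, CC(C)[Si](Cl)(C(C)C)C(C)C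
Why: Standard phenol silylation giving the precursor of the 3-oxy-4-methoxyphenyl Grignard reagent.

Step 11
Reactants: 17 bromo aldehyde; 22 bis(pinacolato)diboron
Product: 23 3-methoxy-5-(4,4,5,5-tetramethyl-1,3,2-dioxaborolan-2-yl)-4-(triisopropylsilyloxy)benzaldehyde
Conditions: PdCl2(dppf) (3 mol%), KOAc (3 equiv), 1,4-dioxane, 85 °C
Reagents that add atoms: bis(pinacolato)diboron, CC1(C)OB(OC1(C)C)B1OC(C)(C)C(C)(C)O1
Why: Miyaura borylation of the aryl bromide; aldehyde and aryl silyl ether are tolerated under the weakly basic acetate conditions.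

Step 12
Reactants: 17 bromo aldehyde; 14 bis(trimethylsilyl) oxasilepine
Product: 26 (3R,4R,5S)-5-[3-bromo-5-methoxy-4-(triisopropylsilyloxy)phenyl]-4-ethenyl-3-(hydroxymethyl)oxolan-3-ol, via spiro-dioxolane 24 (not isolated), via dioxasilolane 25 (not isolated)
Conditions: 14 (1.1 equiv), TMSOTf (0.2 equiv), CH2Cl2, −78 → −30 °C; Et3N; then HF·pyridine, pyridine, THF, 0 °C
Reagents that add atoms: oxasilepine 14, C1O[Si](C(C)C)(C(C)C)C/C=C\[C@]1(O[Si](C)(C)C)CO[Si](C)(C)C
Why: The key-step reaction (see step 19) on the simple aldehyde: silyl-triflate-catalysed acetalisation, ionisation to the oxocarbenium ion on the primary oxygen and intramolecular Hosomi–Sakurai closure, in which the intact siloxane ring should set C8 (vinyl cis to the silyloxymethyl arm) and the (E)-oxocarbenium should set C7 (aryl trans to vinyl); HF·pyridine then frees the diol.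

Step 13
Reactants: 26 tetrahydrofuran diol
Product: 28 (3R,6S,7R)-6-[3-bromo-5-methoxy-4-(triisopropylsilyloxy)phenyl]-7-ethenyl-1,5-dioxaspiro[2.4]heptane, via primary tosylate 27 (not isolated)
Conditions: TsCl (1.05 equiv), Et3N, Bu2SnO (2 mol%), CH2Cl2, 0 °C; then K2CO3, MeOH, 0 °C
Reagents that add atoms: none
Why: Tin-acetal-catalysed selective tosylation of the primary hydroxyl of the 1,2-diol and 3-exo-tet displacement by the tertiary alkoxide (intramolecular Williamson reaction); no bond to the quaternary stereocentre is broken.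

Step 14
Reactants: 28 spiro-epoxide; 19 aryl bromide
Product: 30 (3S,4R,5S)-5-[3-bromo-5-methoxy-4-(triisopropylsilyloxy)phenyl]-4-ethenyl-3-{[3-methoxy-4-(triisopropylsilyloxy)phenyl]methyl}oxolan-3-ol, via aryl Grignard reagent 29 (not isolated)
Conditions: 19, Mg, THF, 40 °C; then 28, CuI (10 mol%), THF, −30 → 0 °C; aq. NH4Cl
Reagents that add atoms: aryl bromide 19 (as 29), COc1cc(Br)ccc1O[Si](C(C)C)(C(C)C)C(C)C
Why: Copper-catalysed SN2 opening of the 2,2-disubstituted epoxide at its CH2 terminus; the C–O bond at the quaternary centre stays, so the tertiary alcohol keeps its configuration and the new benzyl group is cis to the vinyl group.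

Step 15
Reactants: 30 vinyl tetrahydrofuran
Product: 32 (3S,4R,5S)-5-[3-bromo-5-methoxy-4-(triisopropylsilyloxy)phenyl]-4-(hydroxymethyl)-3-{[3-methoxy-4-(triisopropylsilyloxy)phenyl]methyl}oxolan-3-ol, via aldehyde 31 (not isolated)
Conditions: OsO4 (2 mol%), NaIO4 (4 equiv), 2,6-lutidine, 1,4-dioxane/H2O 3:1, rt; extraction; then NaBH4, MeOH, 0 °C
Reagents that add atoms: sodium periodate, [Na+].[O-]I(=O)(=O)=O; water, O (with catalytic OsO4 they supply the new oxygen atom)
Why: Lemieux–Johnson cleavage of the only alkene and immediate borohydride reduction, before the β-hydroxy aldehyde can epimerise or undergo retro-aldol cleavage; C8 keeps its configuration.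

Step 16
Reactants: 32 olivil-type triol
Product: 33 (2S,3S,4S)-4-[3-bromo-5-methoxy-4-(triisopropylsilyloxy)phenyl]-2,3-bis(hydroxymethyl)-7-methoxy-6-(triisopropylsilyloxy)-1,2,3,4-tetrahydronaphthalen-2-ol
Conditions: TfOH (10 mol%), (CF3)2CHOH/CH2Cl2 1:4, 0 °C; NaHCO3
Reagents that add atoms: none
Why: Acid ionises the benzylic C7–O bond (cation stabilised by the para silyloxy group) and the benzyl ring closes the six-membered ring by Friedel–Crafts attack para to its methoxy group (the olivil-to-cycloolivil isomerisation); the new benzylic centre should form trans to the neighbouring CH2OH (pseudo-equatorial aryl), while C8 and C8′ are untouched.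

Step 17
Reactants: 33 tetralin triol; 34 tert-butyl(chloro)diphenylsilane
Product: 35 (2S,3S,4S)-4-[3-bromo-5-methoxy-4-(triisopropylsilyloxy)phenyl]-2,3-bis[(tert-butyldiphenylsilyloxy)methyl]-7-methoxy-6-(triisopropylsilyloxy)-1,2,3,4-tetrahydronaphthalen-2-ol
Conditions: 34 (2.3 equiv), imidazole, DMF, 0 °C → rt
Reagents that add atoms: tert-butyl(chloro)diphenylsilane, CC(C)(C)[Si](Cl)(c1ccccc1)c1ccccc1
Why: Selective silylation of the two primary hydroxyls (the tertiary one is inert to this reagent); TBDPS ethers should survive triflate, HF·pyridine, Grignard and periodate steps.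

Step 18
Reactants: 35 tetralin bromide; 23 boronate aldehyde
Product: 36 biaryl aldehyde: 35 with Br replaced by a 5-formyl-3-methoxy-2-(triisopropylsilyloxy)phenyl group (tetralin 2S,3S,4S unchanged)
Conditions: Pd(OAc)2 (5 mol%), SPhos (10 mol%), K3PO4 (3 equiv), toluene/H2O 10:1, 80 °C
Reagents that add atoms: boronate 23, O=Cc1cc(OC)c(O[Si](C(C)C)(C(C)C)C(C)C)c(c1)B1OC(C)(C)C(C)(C)O1
Why: Suzuki–Miyaura cross-coupling with a dialkylbiarylphosphine ligand suited to the two ortho-silyloxy groups; the biaryl axis carries only two ortho substituents and is not a stereogenic element.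

Step 19
Reactants: 36 biaryl aldehyde; 14 bis(trimethylsilyl) oxasilepine
Product: 39 (3R,4R,5S)-4-ethenyl-3-(hydroxymethyl)-5-Ar-oxolan-3-ol (Ar = the aryl group of 36), via spiro-dioxolane 37 (not isolated), via dioxasilolane 38 (not isolated)
Conditions: 14 (1.3 equiv), TMSOTf (0.3 equiv), CH2Cl2, −78 → −30 °C; Et3N; then HF·pyridine, pyridine, THF, 0 °C
Reagents that add atoms: oxasilepine 14, C1O[Si](C(C)C)(C(C)C)C/C=C\[C@]1(O[Si](C)(C)C)CO[Si](C)(C)C
Why: Silyl-triflate-catalysed acetalisation of the aldehyde by the vicinal bis(trimethylsilyl) ether gives spiro-dioxolane 37; ionisation of its bond to the tertiary oxygen gives the (E)-oxocarbenium ion on the C9′ oxygen, the allylsilane γ-carbon (C8) adds to C7 and silicon passes to the neighbouring oxygen. This is an intramolecular Hosomi–Sakurai (silyl-Prins) reaction, the type known from condensations of 1,2-oxasilepines and other hydroxy allylsilanes with aldehydes to 2-substituted 3-vinyltetrahydrofurans. The five-membered ring closes exo with respect to the allylsilane π bond and endo with respect to C=O+, which the long C···C contact of the β-silyl-stabilised transition state allows. C8 is set by the still intact seven-membered siloxane: its Z alkene holds the CH2O–Si arm of C8′ syn to the alkene carbon that becomes the vinyl group and places the C–Si bond anti to the incoming electrophile, so C7 must add on the face of the C9′ arm and the vinyl group ends cis to the silyloxymethyl arm and trans to the tertiary oxygen. C7 is set by the (E)-oxocarbenium geometry, with the aryl group anti to the tether and away from the exocyclic alkene carbon, giving the 7,8-trans ring, which is also the thermodynamic one should the benzylic ether re-ionise. The step needs ionisation towards the primary oxygen and no exchange of silicon between the two CH2O arms: the oxocarbenium on the tertiary oxygen cannot close a five-membered ring and reverts, and the hindered diisopropylsilyl ether oxygen neither captures the electrophile nor exchanges with TMSOTf at −78 °C.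

Step 20
Reactants: 39 biaryl tetrahydrofuran diol
Product: 41 (3R,6S,7R)-7-ethenyl-6-Ar-1,5-dioxaspiro[2.4]heptane (Ar as in 39), via primary tosylate 40 (not isolated)
Conditions: TsCl (1.05 equiv), Et3N, Bu2SnO (2 mol%), CH2Cl2, 0 °C; then K2CO3, MeOH, 0 °C
Reagents that add atoms: none
Why: Same selective tosylation and Williamson closure as in step 13; the tertiary hydroxyl of the tetralin has no neighbouring leaving group and stays as it is.

Step 21
Reactants: 41 spiro-epoxide; 21 aryl bromide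
Product: 43 (3S,4R,5S)-4-ethenyl-3-{[4-methoxy-3-(triisopropylsilyloxy)phenyl]methyl}-5-Ar-oxolan-3-ol (Ar as in 39), via aryl Grignard reagent 42 (not isolated)
Conditions: 21 (3 equiv), Mg, THF, 40 °C; then 41, CuI (20 mol%), THF, −30 → 0 °C; aq. NH4Cl
Reagents that add atoms: aryl bromide 21 (as 42), COc1ccc(Br)cc1O[Si](C(C)C)(C(C)C)C(C)C
Why: Copper-catalysed SN2 opening at the epoxide CH2 as in step 14 (one extra equivalent of Grignard reagent is consumed by the free tertiary hydroxyl); C8′ keeps its configuration.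

Step 22
Reactants: 43 vinyl compound
Product: 45 hexasilyl ether of the target: (3S,4R,5S)-4-(hydroxymethyl)-3-{[4-methoxy-3-(triisopropylsilyloxy)phenyl]methyl}-5-Ar-oxolan-3-ol (Ar as in 39), via aldehyde 44 (not isolated)
Conditions: OsO4 (2 mol%), NaIO4 (4 equiv), 2,6-lutidine, 1,4-dioxane/H2O 3:1, rt; extraction; then NaBH4, MeOH, 0 °C
Reagents that add atoms: sodium periodate, [Na+].[O-]I(=O)(=O)=O; water, O (with catalytic OsO4 they supply the new oxygen atom)
Why: Lemieux–Johnson cleavage of the only alkene and immediate reduction, as in step 15, with retention at C8.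

Step 23
Reactants: 45 hexasilyl ether
Product: 46 CNP0252244.1 (target)
Conditions: Bu4NF (10 equiv), AcOH (10 equiv), THF (degassed), 0 °C → rt
Reagents that add atoms: none
Why: Fluoride cleaves the four aryl TIPS ethers and the two primary TBDPS ethers; acetic acid buffers the phenoxides, and neither acid nor hydrogenolysis, which would endanger the benzylic tetrahydrofuran ether, is needed.

## Compound list

1 | 2,2-dimethyl-1,3-dioxan-5-one | CC1(C)OCC(=O)CO1 | starting material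
2 | vinylmagnesium bromide | C=C[Mg]Br | starting material
3 | 5-ethenyl-2,2-dimethyl-1,3-dioxan-5-ol | CC1(C)OCC(O)(C=C)CO1 | intermediate
4 | 2-(hydroxymethyl)but-3-ene-1,2-diol | OCC(O)(CO)C=C | intermediate
5 | benzoyl chloride | O=C(Cl)c1ccccc1 | starting material
6 | (2R)-2-hydroxy-2-(hydroxymethyl)but-3-en-1-yl benzoate | OC[C@@](C=C)(O)COC(=O)c1ccccc1 | intermediate
7 | dichlorodi(propan-2-yl)silane | CC(C)[Si](Cl)(Cl)C(C)C | starting material
8 | allylmagnesium bromide | C=CC[Mg]Br | starting material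
9 | chloro(prop-2-en-1-yl)di(propan-2-yl)silane | C=CC[Si](Cl)(C(C)C)C(C)C | intermediate
10 | (2S)-2-hydroxy-2-({[di(propan-2-yl)(prop-2-en-1-yl)silyl]oxy}methyl)but-3-en-1-yl benzoate | C=CC[Si](C(C)C)(C(C)C)OC[C@@](C=C)(O)COC(=O)c1ccccc1 | intermediate
11 | [(6S)-6-hydroxy-2,2-di(propan-2-yl)-2,3,6,7-tetrahydro-1,2-oxasilepin-6-yl]methyl benzoate (Z ring alkene) | C1O[Si](C(C)C)(C(C)C)C/C=C\[C@]1(O)COC(=O)c1ccccc1 | intermediate
12 | 1-(trimethylsilyl)imidazole | C[Si](C)(C)n1ccnc1 | starting material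
13 | (6S)-6-(hydroxymethyl)-2,2-di(propan-2-yl)-2,3,6,7-tetrahydro-1,2-oxasilepin-6-ol | C1O[Si](C(C)C)(C(C)C)C/C=C\[C@]1(O)CO | intermediate (not isolated)
14 | (6S)-2,2-di(propan-2-yl)-6-(trimethylsilyloxy)-6-[(trimethylsilyloxy)methyl]-2,3,6,7-tetrahydro-1,2-oxasilepine | C1O[Si](C(C)C)(C(C)C)C/C=C\[C@]1(O[Si](C)(C)C)CO[Si](C)(C)C | intermediate
15 | 5-bromovanillin (3-bromo-4-hydroxy-5-methoxybenzaldehyde) | O=Cc1cc(Br)c(O)c(OC)c1 | starting material
16 | chlorotri(propan-2-yl)silane | CC(C)[Si](Cl)(C(C)C)C(C)C | starting material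
17 | 3-bromo-5-methoxy-4-(triisopropylsilyloxy)benzaldehyde | O=Cc1cc(Br)c(O[Si](C(C)C)(C(C)C)C(C)C)c(OC)c1 | intermediate
18 | 4-bromo-2-methoxyphenol | COc1cc(Br)ccc1O | starting material
19 | (4-bromo-2-methoxyphenoxy)tri(propan-2-yl)silane | COc1cc(Br)ccc1O[Si](C(C)C)(C(C)C)C(C)C | intermediate
20 | 5-bromo-2-methoxyphenol | COc1ccc(Br)cc1O | starting material
21 | (5-bromo-2-methoxyphenoxy)tri(propan-2-yl)silane | COc1ccc(Br)cc1O[Si](C(C)C)(C(C)C)C(C)C | intermediate
22 | bis(pinacolato)diboron | CC1(C)OB(OC1(C)C)B1OC(C)(C)C(C)(C)O1 | starting material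
23 | 3-methoxy-5-(4,4,5,5-tetramethyl-1,3,2-dioxaborolan-2-yl)-4-(triisopropylsilyloxy)benzaldehyde | O=Cc1cc(OC)c(O[Si](C(C)C)(C(C)C)C(C)C)c(c1)B1OC(C)(C)C(C)(C)O1 | intermediate
24 | spiro-dioxolane: 2-aryl-1,3-dioxolane of the tertiary and the free primary oxygen of 13, spiro-fused to the oxasilepine (aryl of 17; both acetal epimers) | C1O[Si](C(C)C)(C(C)C)C/C=C\[C@]12COC(O2)c1cc(Br)c(O[Si](C(C)C)(C(C)C)C(C)C)c(OC)c1 | intermediate (not isolated)
25 | dioxasilolane: 26 with its two hydroxyl oxygens bridged by Si(iPr)2 | O1C[C@@]2(O[Si]1(C(C)C)C(C)C)CO[C@H](c1cc(Br)c(O[Si](C(C)C)(C(C)C)C(C)C)c(OC)c1)[C@H]2C=C | intermediate (not isolated)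
26 | (3R,4R,5S)-5-[3-bromo-5-methoxy-4-(triisopropylsilyloxy)phenyl]-4-ethenyl-3-(hydroxymethyl)oxolan-3-ol | OC[C@@]1(O)CO[C@H](c2cc(Br)c(O[Si](C(C)C)(C(C)C)C(C)C)c(OC)c2)[C@H]1C=C | intermediate
27 | primary 4-methylbenzenesulfonate of 26 | Cc1ccc(cc1)S(=O)(=O)OC[C@@]2(O)CO[C@H](c3cc(Br)c(O[Si](C(C)C)(C(C)C)C(C)C)c(OC)c3)[C@H]2C=C | intermediate (not isolated)
28 | (3R,6S,7R)-6-[3-bromo-5-methoxy-4-(triisopropylsilyloxy)phenyl]-7-ethenyl-1,5-dioxaspiro[2.4]heptane | C1[C@@]2(O1)CO[C@H](c3cc(Br)c(O[Si](C(C)C)(C(C)C)C(C)C)c(OC)c3)[C@H]2C=C | intermediate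
29 | [3-methoxy-4-(triisopropylsilyloxy)phenyl]magnesium bromide | COc1cc([Mg]Br)ccc1O[Si](C(C)C)(C(C)C)C(C)C | intermediate (not isolated)
30 | (3S,4R,5S)-5-[3-bromo-5-methoxy-4-(triisopropylsilyloxy)phenyl]-4-ethenyl-3-{[3-methoxy-4-(triisopropylsilyloxy)phenyl]methyl}oxolan-3-ol | COc1cc(C[C@@]2(O)CO[C@H](c3cc(Br)c(O[Si](C(C)C)(C(C)C)C(C)C)c(OC)c3)[C@H]2C=C)ccc1O[Si](C(C)C)(C(C)C)C(C)C | intermediate
31 | (2S,3R,4S)-2-[3-bromo-5-methoxy-4-(triisopropylsilyloxy)phenyl]-4-hydroxy-4-{[3-methoxy-4-(triisopropylsilyloxy)phenyl]methyl}oxolane-3-carbaldehyde | COc1cc(C[C@@]2(O)CO[C@H](c3cc(Br)c(O[Si](C(C)C)(C(C)C)C(C)C)c(OC)c3)[C@H]2C=O)ccc1O[Si](C(C)C)(C(C)C)C(C)C | intermediate (not isolated)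
32 | (3S,4R,5S)-5-[3-bromo-5-methoxy-4-(triisopropylsilyloxy)phenyl]-4-(hydroxymethyl)-3-{[3-methoxy-4-(triisopropylsilyloxy)phenyl]methyl}oxolan-3-ol | COc1cc(C[C@@]2(O)CO[C@H](c3cc(Br)c(O[Si](C(C)C)(C(C)C)C(C)C)c(OC)c3)[C@H]2CO)ccc1O[Si](C(C)C)(C(C)C)C(C)C | intermediate
33 | (2S,3S,4S)-4-[3-bromo-5-methoxy-4-(triisopropylsilyloxy)phenyl]-2,3-bis(hydroxymethyl)-7-methoxy-6-(triisopropylsilyloxy)-1,2,3,4-tetrahydronaphthalen-2-ol | Brc1cc(cc(OC)c1O[Si](C(C)C)(C(C)C)C(C)C)[C@H]1c2cc(O[Si](C(C)C)(C(C)C)C(C)C)c(OC)cc2C[C@@](O)(CO)[C@@H]1CO | intermediate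
34 | tert-butyl(chloro)diphenylsilane | CC(C)(C)[Si](Cl)(c1ccccc1)c1ccccc1 | starting material
35 | (2S,3S,4S)-4-[3-bromo-5-methoxy-4-(triisopropylsilyloxy)phenyl]-2,3-bis[(tert-butyldiphenylsilyloxy)methyl]-7-methoxy-6-(triisopropylsilyloxy)-1,2,3,4-tetrahydronaphthalen-2-ol | Brc1cc(cc(OC)c1O[Si](C(C)C)(C(C)C)C(C)C)[C@H]1c2cc(O[Si](C(C)C)(C(C)C)C(C)C)c(OC)cc2C[C@@](O)(CO[Si](c2ccccc2)(c2ccccc2)C(C)(C)C)[C@@H]1CO[Si](c1ccccc1)(c1ccccc1)C(C)(C)C | intermediate
36 | biaryl aldehyde: 35 with Br replaced by 5-formyl-3-methoxy-2-(triisopropylsilyloxy)phenyl | O=Cc1cc(OC)c(O[Si](C(C)C)(C(C)C)C(C)C)c(c1)-c1cc(cc(OC)c1O[Si](C(C)C)(C(C)C)C(C)C)[C@H]1c2cc(O[Si](C(C)C)(C(C)C)C(C)C)c(OC)cc2C[C@@](O)(CO[Si](c2ccccc2)(c2ccccc2)C(C)(C)C)[C@@H]1CO[Si](c1ccccc1)(c1ccccc1)C(C)(C)C | intermediate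
37 | spiro-dioxolane: acetal of aldehyde 36 with the tertiary and the free primary oxygen of 13, spiro-fused to the oxasilepine (both acetal epimers) | C1O[Si](C(C)C)(C(C)C)C/C=C\[C@]12COC(O2)c1cc(OC)c(O[Si](C(C)C)(C(C)C)C(C)C)c(c1)-c1cc(cc(OC)c1O[Si](C(C)C)(C(C)C)C(C)C)[C@H]1c2cc(O[Si](C(C)C)(C(C)C)C(C)C)c(OC)cc2C[C@@](O)(CO[Si](c2ccccc2)(c2ccccc2)C(C)(C)C)[C@@H]1CO[Si](c1ccccc1)(c1ccccc1)C(C)(C)C | intermediate (not isolated)
38 | dioxasilolane: 39 with its two hydroxyl oxygens bridged by Si(iPr)2 | O1C[C@@]2(O[Si]1(C(C)C)C(C)C)CO[C@H](c1cc(OC)c(O[Si](C(C)C)(C(C)C)C(C)C)c(c1)-c1cc(cc(OC)c1O[Si](C(C)C)(C(C)C)C(C)C)[C@H]1c3cc(O[Si](C(C)C)(C(C)C)C(C)C)c(OC)cc3C[C@@](O)(CO[Si](c3ccccc3)(c3ccccc3)C(C)(C)C)[C@@H]1CO[Si](c1ccccc1)(c1ccccc1)C(C)(C)C)[C@H]2C=C | intermediate (not isolated)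
39 | (3R,4R,5S)-4-ethenyl-3-(hydroxymethyl)-5-Ar-oxolan-3-ol, Ar = aryl group of 36 | OC[C@@]1(O)CO[C@H](c2cc(OC)c(O[Si](C(C)C)(C(C)C)C(C)C)c(c2)-c2cc(cc(OC)c2O[Si](C(C)C)(C(C)C)C(C)C)[C@H]2c3cc(O[Si](C(C)C)(C(C)C)C(C)C)c(OC)cc3C[C@@](O)(CO[Si](c3ccccc3)(c3ccccc3)C(C)(C)C)[C@@H]2CO[Si](c2ccccc2)(c2ccccc2)C(C)(C)C)[C@H]1C=C | intermediate
40 | primary 4-methylbenzenesulfonate of 39 | Cc1ccc(cc1)S(=O)(=O)OC[C@@]2(O)CO[C@H](c3cc(OC)c(O[Si](C(C)C)(C(C)C)C(C)C)c(c3)-c3cc(cc(OC)c3O[Si](C(C)C)(C(C)C)C(C)C)[C@H]3c4cc(O[Si](C(C)C)(C(C)C)C(C)C)c(OC)cc4C[C@@](O)(CO[Si](c4ccccc4)(c4ccccc4)C(C)(C)C)[C@@H]3CO[Si](c3ccccc3)(c3ccccc3)C(C)(C)C)[C@H]2C=C | intermediate (not isolated)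
41 | (3R,6S,7R)-7-ethenyl-6-Ar-1,5-dioxaspiro[2.4]heptane, Ar as in 39 | C1[C@@]2(O1)CO[C@H](c3cc(OC)c(O[Si](C(C)C)(C(C)C)C(C)C)c(c3)-c3cc(cc(OC)c3O[Si](C(C)C)(C(C)C)C(C)C)[C@H]3c4cc(O[Si](C(C)C)(C(C)C)C(C)C)c(OC)cc4C[C@@](O)(CO[Si](c4ccccc4)(c4ccccc4)C(C)(C)C)[C@@H]3CO[Si](c3ccccc3)(c3ccccc3)C(C)(C)C)[C@H]2C=C | intermediate
42 | [4-methoxy-3-(triisopropylsilyloxy)phenyl]magnesium bromide | COc1ccc([Mg]Br)cc1O[Si](C(C)C)(C(C)C)C(C)C | intermediate (not isolated)
43 | (3S,4R,5S)-4-ethenyl-3-{[4-methoxy-3-(triisopropylsilyloxy)phenyl]methyl}-5-Ar-oxolan-3-ol, Ar as in 39 | COc1ccc(C[C@@]2(O)CO[C@H](c3cc(OC)c(O[Si](C(C)C)(C(C)C)C(C)C)c(c3)-c3cc(cc(OC)c3O[Si](C(C)C)(C(C)C)C(C)C)[C@H]3c4cc(O[Si](C(C)C)(C(C)C)C(C)C)c(OC)cc4C[C@@](O)(CO[Si](c4ccccc4)(c4ccccc4)C(C)(C)C)[C@@H]3CO[Si](c3ccccc3)(c3ccccc3)C(C)(C)C)[C@H]2C=C)cc1O[Si](C(C)C)(C(C)C)C(C)C | intermediate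
44 | aldehyde: 43 with CH=CH2 replaced by CHO (2S,3R,4S at the oxolane-3-carbaldehyde) | COc1ccc(C[C@@]2(O)CO[C@H](c3cc(OC)c(O[Si](C(C)C)(C(C)C)C(C)C)c(c3)-c3cc(cc(OC)c3O[Si](C(C)C)(C(C)C)C(C)C)[C@H]3c4cc(O[Si](C(C)C)(C(C)C)C(C)C)c(OC)cc4C[C@@](O)(CO[Si](c4ccccc4)(c4ccccc4)C(C)(C)C)[C@@H]3CO[Si](c3ccccc3)(c3ccccc3)C(C)(C)C)[C@H]2C=O)cc1O[Si](C(C)C)(C(C)C)C(C)C | intermediate (not isolated)
45 | hexasilyl ether of the target (four aryl O-TIPS, two CH2O-TBDPS on the tetralin; oxolane 3S,4R,5S; tetralin 2S,3S,4S) | COc1ccc(C[C@@]2(O)CO[C@H](c3cc(OC)c(O[Si](C(C)C)(C(C)C)C(C)C)c(c3)-c3cc(cc(OC)c3O[Si](C(C)C)(C(C)C)C(C)C)[C@H]3c4cc(O[Si](C(C)C)(C(C)C)C(C)C)c(OC)cc4C[C@@](O)(CO[Si](c4ccccc4)(c4ccccc4)C(C)(C)C)[C@@H]3CO[Si](c3ccccc3)(c3ccccc3)C(C)(C)C)[C@H]2CO)cc1O[Si](C(C)C)(C(C)C)C(C)C | intermediate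
46 | CNP0252244.1 | COc1ccc(C[C@@]2(O)CO[C@H](c3cc(OC)c(O)c(-c4cc([C@H]5c6cc(O)c(OC)cc6C[C@@](O)(CO)[C@@H]5CO)cc(OC)c4O)c3)[C@H]2CO)cc1O | target

## Summary

Total step count: 23. Longest linear sequence: 18 steps (steps 1–3, 5–7, 12–23).

Steps most likely to fail:

1. Step 19. Process at risk: ionisation of acetal 37 mainly towards the tertiary oxygen, with leakage into oxonia-Cope/aldol-type or fragmentation channels, or re-ionisation of the benzylic ether after closure; both are more likely on the hindered, polyoxygenated biaryl aldehyde than on 17. Fallback (biaryl bond made last, so that the ring-forming event is the one already run in step 12): epoxide 28 is opened by Grignard reagent 42 (from 21, CuI) to give the olivil-type bromo alkene F1; Lemieux–Johnson cleavage gives the aldehyde F2 and NaBH4 the bromo diol F3; bromide 35 is converted by Miyaura borylation (bis(pinacolato)diboron, PdCl2(dppf), KOAc) into the tetralin boronate F4; Suzuki–Miyaura coupling of F3 with F4 (Pd(OAc)2, SPhos, K3PO4) gives 45, where the route resumes at step 23.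

2. Step 3. Process at risk: insufficient enantioselection or the opposite sense of induction in the desymmetrising benzoylation, and later acyl migration between the two primary oxygens. Fallback (chirality from a Sharpless asymmetric epoxidation, whose facial sense is predictable): commercial 2-methylidenepropane-1,3-diol is monosilylated with 9 (imidazole) to the allylic alcohol F5; epoxidation with Ti(OiPr)4, L-(+)-diethyl tartrate and tert-butyl hydroperoxide gives the (S)-epoxy alcohol F6; Parikh–Doering oxidation gives the epoxy aldehyde F7; Wittig methylenation (Ph3P=CH2) gives the vinyl epoxide F8; ring-closing metathesis gives the spiro-epoxide oxasilepine F9; hydroxide (KOH, DMSO/H2O) opens the epoxide at its CH2 terminus to give diol 13, which is silylated to 14 as in the second stage of step 7.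

3. Step 16. Process at risk: loss of the aryl silyl ether under acid followed by quinone-methide oligomerisation, or re-closure of the ring-opened cation to the tetrahydrofuran instead of C–C closure. Fallback (cation generated through the free phenol, the mode known for the natural olivil-to-cycloolivil change): 32 is desilylated with Bu4NF to the bisphenol F10; dilute acid (HCO2H, rt) isomerises it through the para-quinone methide to the tetralin bisphenol F11; selective silylation of the two phenoxides (K2CO3, chlorotri(propan-2-yl)silane 16, DMF) returns 33.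

Further compounds
F1 | step 19 | (3S,4R,5S)-5-[3-bromo-5-methoxy-4-(triisopropylsilyloxy)phenyl]-4-ethenyl-3-{[4-methoxy-3-(triisopropylsilyloxy)phenyl]methyl}oxolan-3-ol | COc1ccc(C[C@@]2(O)CO[C@H](c3cc(Br)c(O[Si](C(C)C)(C(C)C)C(C)C)c(OC)c3)[C@H]2C=C)cc1O[Si](C(C)C)(C(C)C)C(C)C
F2 | step 19 | aldehyde from F1 (CH=CH2 replaced by CHO) | COc1ccc(C[C@@]2(O)CO[C@H](c3cc(Br)c(O[Si](C(C)C)(C(C)C)C(C)C)c(OC)c3)[C@H]2C=O)cc1O[Si](C(C)C)(C(C)C)C(C)C
F3 | step 19 | (3S,4R,5S)-5-[3-bromo-5-methoxy-4-(triisopropylsilyloxy)phenyl]-4-(hydroxymethyl)-3-{[4-methoxy-3-(triisopropylsilyloxy)phenyl]methyl}oxolan-3-ol | COc1ccc(C[C@@]2(O)CO[C@H](c3cc(Br)c(O[Si](C(C)C)(C(C)C)C(C)C)c(OC)c3)[C@H]2CO)cc1O[Si](C(C)C)(C(C)C)C(C)C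
F4 | step 19 | pinacol boronate of 35 (Br replaced by 4,4,5,5-tetramethyl-1,3,2-dioxaborolan-2-yl) | CC1(C)OB(OC1(C)C)c1cc(cc(OC)c1O[Si](C(C)C)(C(C)C)C(C)C)[C@H]1c2cc(O[Si](C(C)C)(C(C)C)C(C)C)c(OC)cc2C[C@@](O)(CO[Si](c2ccccc2)(c2ccccc2)C(C)(C)C)[C@@H]1CO[Si](c1ccccc1)(c1ccccc1)C(C)(C)C
F5 | step 3 | 2-({[di(propan-2-yl)(prop-2-en-1-yl)silyl]oxy}methyl)prop-2-en-1-ol | C=CC[Si](C(C)C)(C(C)C)OCC(=C)CO
F6 | step 3 | [(2S)-2-({[di(propan-2-yl)(prop-2-en-1-yl)silyl]oxy}methyl)oxiran-2-yl]methanol | C=CC[Si](C(C)C)(C(C)C)OC[C@@]1(CO)OC1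
F7 | step 3 | (2S)-2-({[di(propan-2-yl)(prop-2-en-1-yl)silyl]oxy}methyl)oxirane-2-carbaldehyde | C=CC[Si](C(C)C)(C(C)C)OC[C@@]1(C=O)OC1
F8 | step 3 | (2S)-2-ethenyl-2-({[di(propan-2-yl)(prop-2-en-1-yl)silyl]oxy}methyl)oxirane | C=CC[Si](C(C)C)(C(C)C)OC[C@@]1(C=C)OC1
F9 | step 3 | (3S)-6,6-di(propan-2-yl)-1,5-dioxa-6-silaspiro[2.6]non-8-ene | C1O[Si](C(C)C)(C(C)C)C/C=C\[C@]12CO2
F10 | step 16 | (3S,4R,5S)-5-(3-bromo-4-hydroxy-5-methoxyphenyl)-3-[(4-hydroxy-3-methoxyphenyl)methyl]-4-(hydroxymethyl)oxolan-3-ol | COc1cc(C[C@@]2(O)CO[C@H](c3cc(Br)c(O)c(OC)c3)[C@H]2CO)ccc1O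
F11 | step 16 | (2S,3S,4S)-4-(3-bromo-4-hydroxy-5-methoxyphenyl)-2,3-bis(hydroxymethyl)-7-methoxy-1,2,3,4-tetrahydronaphthalene-2,6-diol | Brc1cc(cc(OC)c1O)[C@H]1c2cc(O)c(OC)cc2C[C@@](O)(CO)[C@@H]1CO
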